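**Strategy.** The 3α,4β-diol is read as an anti-hydrated C3=C4 double bond, and that double bond as the trace of an alkyne. Everything rests on the C4–C5 bond: a gold(I)-catalysed 6-endo-dig carbocyclisation of a silyl enol ether onto a pent-3-ynyl chain closes the diol-bearing ring (C10, C1–C5) last and, in the same operation, delivers the 4-methyl-Δ3 olefin. The step exploits the C6 oxygen (it makes ring-fusion carbon C5 the enol carbon), the quaternary C10 (it carries the tether) and the methyl on C4 (the alkyne cap). Its precursor is a monocyclic silyl enol ether obtained from (S)-piperitone by conjugate addition; menthone supplies the absolute configuration.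

Key step: step 3

Remark: eudesmane numbering (C1–C15) is used for all bicyclic compounds and for the corresponding carbons of their monocyclic precursors; β is the face of the C10 methyl group.
Remark: (−)-menthone free of isomenthone is assumed, because its isopropyl-bearing carbon is the only source of absolute configuration.

Step 1
Reactants: 1 (−)-menthone [(2S,5R)-5-methyl-2-(propan-2-yl)cyclohexan-1-one]
Product: 3 (S)-(+)-piperitone [(6S)-3-methyl-6-(propan-2-yl)cyclohex-2-en-1-one], via menthone trimethylsilyl enol ether 2 (not isolated)
Conditions: LDA, TMSCl, THF, −78 °C; then Pd(OAc)2 (10 mol %), O2 (1 atm), DMSO, rt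
Reagents that add atoms: none
Why: Kinetic deprotonation occurs at the CH2 group and not at the isopropyl-bearing carbon, and Saegusa–Ito oxidation of the silyl enol ether places the double bond towards the methyl-bearing carbon, so the (S) centre next to the carbonyl is carried over unchanged while the methyl-bearing centre disappears.

Step 2
Reactants: 3 (S)-(+)-piperitone; 4 5-bromopent-2-yne
Product: 6 trimethyl{[(3S,6S)-3-methyl-3-(pent-3-yn-1-yl)-6-(propan-2-yl)cyclohex-1-en-1-yl]oxy}silane (pentynyl chain trans to isopropyl), via pent-3-yn-1-ylmagnesium bromide 5 (not isolated)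
Conditions: 4, Mg, THF, rt; then 3, CuBr·SMe2 (10 mol %), TMSCl, DMPU, THF, −78 → −40 °C; Et3N, pentane, cold aq. NaHCO3
Reagents that add atoms: chlorotrimethylsilane, C[Si](C)(C)Cl
Why: Copper-catalysed, TMSCl-accelerated conjugate addition of the Grignard reagent to the β,β-disubstituted enone creates quaternary C10, the chain entering axially on the face anti to the C7 isopropyl group (held pseudoaxial by A(1,2) strain with the developing O–Si group), and silylation traps the enolate regiospecifically at C5=C6 so that C7 is never enolised.

Step 3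
Reactants: 6 silyl enol ether
Product: 7 5β-eudesm-3-en-6-one (cis-fused; H-5 and CH3-10 both β; 7β-isopropyl)
Conditions: [(Me4tBuXPhos)Au(NCMe)]SbF6 (5 mol %), MeOH (1.5 equiv), CH2Cl2, 0 °C → rt
Reagents that add atoms: none
Why: The cationic gold(I) complex activates the C3≡C4 triple bond, the enol ether carbon C5 attacks C4 anti to gold, and methanol removes the silyl group from the oxocarbenium ion and protonates the C3–Au bond, so that the C4–C5 bond, the C6 ketone and the C3=C4 double bond carrying the former alkyne methyl on C4 appear together. The closest known reaction type is the gold(I)-catalysed Conia-ene-type carbocyclisation of silyl enol ethers onto tethered alkynes. Ring A (C10, C1, C2, C3, C4, C5) closes in the 6-endo-dig mode and no other ring is formed. The new stereocentre C5 is controlled by the tether on C10: C4 can only reach the face of C5 on which the chain lies, anti to the pseudoaxial C10 methyl, which should give the cis-fused ketone (H-5 cis to CH3-10) that step 4 corrects. The selectivity needed is 6-endo over 5-exo attack (C5 on C3 would give a hydrindanone), and it is secured by the very bulky biaryl phosphine ligand and by the methyl cap that makes both alkyne carbons substituted, while the site of the nucleophile is fixed because only C5 is an enol carbon. The neutral conditions leave the C7 stereocentre next to the new ketone untouched.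

Step 4
Reactants: 7 5β-eudesm-3-en-6-one
Product: 10 5α-eudesm-3-en-6β-ol, via lithium Δ3,5-dienolate 8 (not isolated), via 5α-eudesm-3-en-6-one 9 (not isolated)
Conditions: LiHMDS, THF, −78 → −40 °C; AcOH (1.0 equiv), −78 °C; then L-Selectride, −78 °C; aq. NH4Cl
Reagents that add atoms: none
Why: C5–H, the only proton that is both α to the ketone and allylic, is removed selectively to give the Δ3,5-dienolate, which is protonated kinetically at its α-carbon C5 on the face anti to the perpendicular C10 methyl (deconjugation-type α-protonation, leading to the trans-fused ketone that is also the more stable one), and L-Selectride then delivers hydride to C6 from the α-face because the β-face is shielded by the syn-axial C10 methyl, so the new alcohol is axial 6β and cis to the 7β-isopropyl group (the menthone to neomenthol sense).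

Step 5
Reactants: 10 5α-eudesm-3-en-6β-ol
Product: 11 5α-eudesm-3-en-6β-yl benzoate
Conditions: n-BuLi, THF, −78 °C; BzCl, −78 → 0 °C
Reagents that add atoms: benzoyl chloride, O=C(Cl)c1ccccc1
Why: Acylation of the lithium alkoxide is the reliable way to esterify a hindered axial secondary alcohol, and no stereocentre is touched.

Step 6
Reactants: 11 5α-eudesm-3-en-6β-yl benzoate
Product: 13 3α,4β-dihydroxy-5α-eudesman-6β-yl benzoate (target), via 3α,4α-epoxide 12 (not isolated)
Conditions: DMDO, acetone, 0 °C; then THF–H2O, HClO4 (5 mol %), 0 °C → rt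
Reagents that add atoms: dimethyldioxirane, CC1(C)OO1; water, O
Why: Dimethyldioxirane epoxidises the trisubstituted C3=C4 bond on the α-face because the β-face is shielded by the syn-axial C10 methyl and 6β-benzoate, and acid-catalysed opening by water then takes place at the tertiary carbon C4 with inversion from the β-face (trans-diaxial Fürst–Plattner opening, in which participation of the 1,3-diaxial benzoate would deliver the same 4β-oxygen), giving the 3α,4β-diol.

**Compound list**

1 | (−)-menthone, (2S,5R)-5-methyl-2-(propan-2-yl)cyclohexan-1-one | CC(C)[C@@H]1CC[C@@H](C)CC1=O | starting material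
2 | trimethyl{[(3R,6S)-3-methyl-6-(propan-2-yl)cyclohex-1-en-1-yl]oxy}silane (kinetic enol ether of 1) | CC(C)[C@@H]1CC[C@@H](C)C=C1O[Si](C)(C)C | intermediate
3 | (S)-(+)-piperitone, (6S)-3-methyl-6-(propan-2-yl)cyclohex-2-en-1-one | CC(C)[C@@H]1CCC(C)=CC1=O | intermediate
4 | 5-bromopent-2-yne | CC#CCCBr | starting material
5 | pent-3-yn-1-ylmagnesium bromide | CC#CCC[Mg]Br | intermediate
6 | trimethyl{[(3S,6S)-3-methyl-3-(pent-3-yn-1-yl)-6-(propan-2-yl)cyclohex-1-en-1-yl]oxy}silane (chain trans to isopropyl; C10 methyl cis to isopropyl) | CC(C)[C@@H]1CC[C@@](C)(CCC#CC)C=C1O[Si](C)(C)C | intermediate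
7 | 5β-eudesm-3-en-6-one (cis-decalin; H-5 β, CH3-10 β, 7β-isopropyl, 4-methyl on C3=C4) | CC(C)[C@@H]1CC[C@@]2(C)CCC=C(C)[C@H]2C1=O | intermediate
8 | lithium Δ3,5-dienolate of 7 (C3=C4 and C5=C6–OLi; CH3-10 β, 7β-isopropyl) | CC(C)[C@@H]1CC[C@@]2(C)CCC=C(C)C2=C1[O-].[Li+] | intermediate
9 | 5α-eudesm-3-en-6-one (trans-decalin; H-5 α, CH3-10 β, 7β-isopropyl) | CC(C)[C@@H]1CC[C@@]2(C)CCC=C(C)[C@@H]2C1=O | intermediate
10 | 5α-eudesm-3-en-6β-ol (axial 6β-OH cis to 7β-isopropyl) | CC(C)[C@@H]1CC[C@@]2(C)CCC=C(C)[C@@H]2[C@@H]1O | intermediate
11 | 5α-eudesm-3-en-6β-yl benzoate | CC(C)[C@@H]1CC[C@@]2(C)CCC=C(C)[C@@H]2[C@@H]1OC(=O)c1ccccc1 | intermediate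
12 | 3α,4α-epoxy-5α-eudesman-6β-yl benzoate (epoxide oxygen α, 4-methyl β) | CC(C)[C@@H]1CC[C@@]2(C)CC[C@H]3O[C@@]3(C)[C@@H]2[C@@H]1OC(=O)c1ccccc1 | intermediate
13 | 3α,4β-dihydroxy-5α-eudesman-6β-yl benzoate, (1R,2S,4aS,7R,8R,8aS)-7,8-dihydroxy-4a,8-dimethyl-2-(propan-2-yl)decahydronaphthalen-1-yl benzoate | CC(C)[C@@H]1CC[C@@]2(C)CC[C@@H](O)[C@](C)(O)[C@@H]2[C@@H]1OC(=O)c1ccccc1 | target

**Step count and risks**

Total step count: 6. Longest linear sequence: 6 steps (1 → 13); bromide 4 enters at step 2.

Steps most likely to fail:

Step 3 (key step). What may go wrong: attack of C5 on the proximal alkyne carbon C3 (5-exo-dig closure to a hydrindanone), or loss of the trimethylsilyl group to methanol before the C–C bond forms. Fallback (ring A by aldol condensation instead of cycloisomerisation; it sets out from 3 and comes back at 9): 2-(3-chloropropyl)-2-methyl-1,3-dioxolane is converted with magnesium into [3-(2-methyl-1,3-dioxolan-2-yl)propyl]magnesium chloride F1, which is added to 3 under copper catalysis (CuBr·SMe2, TMSCl, THF, −78 °C; aqueous NH4Cl) to give the keto ketal F2. 2 M HCl in THF at reflux should cleave the ketal to the 1,7-diketone F3, which cyclises in the same flask by aldol condensation (C5 onto the C4 carbonyl) to eudesm-4-en-6-one F4. KOtBu in t-BuOH then gives the extended potassium dienolate F5, and a cold acetic acid quench protonates C5 from the α-face to give 9, which is reduced as in step 4. In this detour C7 is exposed to enolising acid and base, so its 7-epimer would have to be removed at alcohol 10.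

Step 2. What may go wrong: insufficient facial discrimination at C10 (the only control is 1,4-induction from C7 across the ring), or deprotonation of 3 by the Grignard reagent with erosion of enantiomeric purity. Fallback (stereocontrol moved from the substrate to the catalyst; it sets out from 3 and comes back at 6): Grignard reagent 5 is added with Cu(OTf)2 and a chiral N-heterocyclic carbene ligand of the matched sense in Et2O at −30 °C (copper-catalysed asymmetric conjugate addition to a β-methyl enone), and the magnesium enolate is then silylated in the flask with TMSCl/Et3N. No new compound arises (F0).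

Step 6. What may go wrong: capture of the cationic C4 centre by the neighbouring benzoate carbonyl with acyl shift to O4, or proton loss to an allylic alcohol, instead of water entering from the hindered β-face. Fallback (diol before ester; it sets out from 10 and comes back at 13): DMDO epoxidises the free alcohol 10 to 3α,4α-epoxy-5α-eudesman-6β-ol F6, and aqueous HClO4 opens it to 5α-eudesmane-3α,4β,6β-triol F7 with no acyl group nearby. Excess BzCl with DMAP in pyridine then acylates both secondary hydroxyls to the 3α,6β-dibenzoate F8, and K2CO3 in MeOH at 0 °C should remove the less hindered 3-benzoate first, leaving 13.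

Further compounds
F1 | step 3 | [3-(2-methyl-1,3-dioxolan-2-yl)propyl]magnesium chloride | CC1(CCC[Mg]Cl)OCCO1
F2 | step 3 | 6-isopropyl-3-methyl-3-[3-(2-methyl-1,3-dioxolan-2-yl)propyl]cyclohexan-1-one (6S; chain trans to isopropyl) | CC(C)[C@@H]1CC[C@@](C)(CCCC2(C)OCCO2)CC1=O
F3 | step 3 | 6-isopropyl-3-methyl-3-(4-oxopentyl)cyclohexan-1-one (6S; chain trans to isopropyl) | CC(C)[C@@H]1CC[C@@](C)(CCCC(C)=O)CC1=O
F4 | step 3 | eudesm-4-en-6-one (CH3-10 β, 7β-isopropyl) | CC(C)[C@@H]1CC[C@@]2(C)CCCC(C)=C2C1=O
F5 | step 3 | potassium Δ3,5-dienolate of F4 | CC(C)[C@@H]1CC[C@@]2(C)CCC=C(C)C2=C1[O-].[K+]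
F0 | step 2 | none | none
F6 | step 6 | 3α,4α-epoxy-5α-eudesman-6β-ol | CC(C)[C@@H]1CC[C@@]2(C)CC[C@H]3O[C@@]3(C)[C@@H]2[C@@H]1O
F7 | step 6 | 5α-eudesmane-3α,4β,6β-triol | CC(C)[C@@H]1CC[C@@]2(C)CC[C@@H](O)[C@](C)(O)[C@@H]2[C@@H]1O
F8 | step 6 | 4β-hydroxy-5α-eudesmane-3α,6β-diyl dibenzoate | CC(C)[C@@H]1CC[C@@]2(C)CC[C@@H](OC(=O)c3ccccc3)[C@](C)(O)[C@@H]2[C@@H]1OC(=O)c1ccccc1
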